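The route rests on the C1–C10 bond, the fusion bond shared by six-membered ring A (C1, C14, C13, C12, C11, C10) and ten-membered ring B (C1 to C10). Without it, these fourteen carbons form one cembrane-like ring, so a 14-membered epoxy enone is built and closed across the ring, copying the presumed cembrane-to-briarane biosynthesis. Trivalent titanium opens the C1–C2 epoxide to a tertiary C1 radical that adds to C10 of the C10=C11–C12 enone; one operation forms both carbocycles, the quaternary C1, C10, C11 and the C2 hydroxyl. The macrocycle is assembled from L-arabinose (C6 to C10), a propionate, a ketophosphonate and a Sharpless-derived epoxy aldehyde.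

Key step: step 19

Remark on numbering: briarane numbering is used. C1 is the quaternary carbon (methyl C15), C2 and C3 carry acetoxy groups, C4 is CH2, C5 carries the methylene C16, C6 carries Cl, C7 the lactone oxygen, C8 the tertiary hydroxyl, C9 an acetoxy group, C10 is the ring-fusion CH, C11 carries methyl C20, C12 is the ketone, C13=C14 is the enone alkene; the lactone is C17 (methyl C18) and C19.

Assumption: ethyl (E)-2-methyl-4-oxobut-2-enoate and diethyl (3-oxobutan-2-yl)phosphonate are taken as purchasable building blocks.

Step 1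
Reactants: 1 L-arabinose
Product: 2 5-O-(tert-butyldiphenylsilyl)-L-arabinofuranose (anomer mixture)
Conditions: TBDPSCl, imidazole, DMF, 0 °C to rt
Reagents that add atoms: tert-butyldiphenylsilyl chloride, CC(C)(C)[Si](Cl)(c1ccccc1)c1ccccc1
Why: The bulky silyl chloride should react only with the primary hydroxyl, which exists only in the furanose tautomer, so the pyranose–furanose equilibrium drains into the 5-O-silyl furanose (regioselective silyl ether formation).

Step 2
Reactants: 2 5-O-TBDPS-L-arabinofuranose
Product: 3 5-O-TBDPS-1,2-O-isopropylidene-β-L-arabinofuranose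
Conditions: 2,2-dimethoxypropane, p-TsOH (cat.), acetone, rt
Reagents that add atoms: 2,2-dimethoxypropane, COC(C)(C)OC
Why: Acid-catalysed acetal exchange should close the dioxolane on the only cis-1,2-diol (O1/O2 of the β-furanose) and leave the C3 hydroxyl free (isopropylidene acetal formation).

Step 3
Reactants: 3 5-O-TBDPS-1,2-O-isopropylidene-β-L-arabinofuranose
Product: 4 5-O-TBDPS-1,2-O-isopropylidene-β-L-threo-pentofuranos-3-ulose
Conditions: Dess–Martin periodinane, NaHCO3, CH2Cl2, rt
Reagents that add atoms: none
Why: Dess–Martin oxidation of the single free secondary alcohol should give the ketone (future C8) without touching the acetal or the silyl ether.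

Step 4
Reactants: 4 the 3-ulose; 5 tert-butyl propionate
Product: 6 5-O-TBDPS-1,2-O-isopropylidene-3-C-[(1R)-1-(tert-butoxycarbonyl)ethyl]-β-L-lyxofuranose (tertiary hydroxyl on the dioxolane face)
Conditions: 5, LiN(iPr)2, THF/DMPU, −78 °C; then 4; NH4Cl
Reagents that add atoms: none
Why: In this ester-enolate aldol addition to a ketone, the Z(O)-lithium enolate should attack the face anti to both the dioxolane and the CH2OSi group (both on the same face), which fixes C8, while a closed chair transition state sets C17, a centre that stays correctable because it is α to the carbonyl.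

Step 5
Reactants: 6 the aldol adduct
Product: 7 γ-lactone (C19 on O7) with C6 as diethyl dithioacetal, free C8 and C9 hydroxyls and C10 O-TBDPS ether
Conditions: EtSH, TFA, CH2Cl2, 0 °C to rt; then CSA (cat.), PhMe, 50 °C
Reagents that add atoms: ethanethiol, CCS
Why: Acid should remove the acetal and the tert-butyl ester while ethanethiol traps C6 as the open-chain dithioacetal, after which reversible acid-catalysed γ-lactonization should settle on O7, the lactone whose two carbon chains (C6 and C9) are trans, and not on O9 (dithioacetal formation and thermodynamic lactonization).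

Step 6
Reactants: 7 the lactone diol
Product: 8 9-O-acetate of 7
Conditions: Ac2O, pyridine, DMAP (cat.), CH2Cl2, 0 °C
Reagents that add atoms: acetic anhydride, CC(=O)OC(C)=O
Why: Acetylation should take place at the only secondary alcohol and leave the hindered tertiary C8 hydroxyl free, which also locks the lactone on O7.

Step 7
Reactants: 8 the 9-acetate
Product: 9 primary C10 alcohol
Conditions: HF·pyridine, pyridine, THF, 0 °C to rt
Reagents that add atoms: none
Why: Acidic fluoride should cleave the primary silyl ether without the O9-to-O10 acetyl migration that basic fluoride could cause (desilylation).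

Step 8
Reactants: 9 the primary alcohol
Product: 10 C10 aldehyde (α-acetoxy aldehyde, used crude)
Conditions: SO3·pyridine, DMSO, Et3N, CH2Cl2, 0 °C
Reagents that add atoms: none
Why: Parikh–Doering oxidation should give the aldehyde and tolerate the dithioacetal, which hypervalent iodine oxidants could cleave.

Step 9
Reactants: 11 ethyl (E)-2-methyl-4-oxobut-2-enoate; 12 allenyltributylstannane
Product: 13 ethyl (2E,4S)-4-hydroxy-2-methylhept-2-en-6-ynoate
Conditions: (S)-BINOL (cat.), Ti(OiPr)4 (cat.), 4 Å MS, CH2Cl2, −20 °C; aq. KF
Reagents that add atoms: none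
Why: In this Keck-type asymmetric propargylation the BINOL–titanium Lewis acid should direct SE2' addition of the allenylstannane to the si face of the aldehyde, which sets C3.

Step 10
Reactants: 13 the homopropargylic alcohol
Product: 14 ethyl (2E,4S)-4-hydroxy-6-iodo-2-methylhepta-2,6-dienoate
Conditions: NaI, TMSCl, H2O, MeCN, rt
Reagents that add atoms: sodium iodide, [Na+].[I-]
Why: Markovnikov hydroiodination of the terminal alkyne by HI made in the flask should give the 2-iodo-1-alkene (C5 with C16) needed for the chromium coupling, the electron-poor enoate being inert.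

Step 11
Reactants: 14 the iodo enoate
Product: 15 (2E,4S)-6-iodo-2-methylhepta-2,6-diene-1,4-diol
Conditions: i-Bu2AlH, CH2Cl2, −78 °C; aq. potassium sodium tartrate
Reagents that add atoms: none
Why: 1,2-Reduction of the enoate by the aluminium hydride should give the E-allylic alcohol (C14) without touching the iodoalkene.

Step 12
Reactants: 15 the allylic diol
Product: 16 [(2S,3S)-3-[(1S)-1-hydroxy-3-iodobut-3-enyl]-2-methyloxiran-2-yl]methanol (C1–C2 epoxide)
Conditions: Ti(OiPr)4 (cat.), L-(+)-diisopropyl tartrate (cat.), t-BuOOH, 4 Å MS, CH2Cl2, −20 °C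
Reagents that add atoms: tert-butyl hydroperoxide, CC(C)(C)OO
Why: In this Sharpless asymmetric epoxidation the primary allylic alcohol binds the titanium tartrate and the L-(+)-tartrate should deliver oxygen to the face that gives the required C2 configuration in the trans epoxide, while the secondary C3 hydroxyl (cis β-methyl) and the iodoalkene should not compete.

Step 13
Reactants: 16 the epoxy diol
Product: 17 epoxy aldehyde (C14 aldehyde, C3 hydroxyl free, configurations as in 16)
Conditions: TEMPO (cat.), PhI(OAc)2, CH2Cl2, rt
Reagents that add atoms: none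
Why: Oxoammonium oxidation should take the primary alcohol selectively, and the product can neither epimerize (quaternary α-carbon) nor close to a lactol (C14 and C3 are trans on the epoxide).

Step 14
Reactants: 17 the epoxy aldehyde
Product: 18 C3 acetate of 17
Conditions: Ac2O, pyridine, DMAP (cat.), CH2Cl2, 0 °C
Reagents that add atoms: acetic anhydride, CC(=O)OC(C)=O
Why: Acetylation should install the C3 acetate before any alkoxide is generated next to the epoxide, which avoids Payne rearrangement later.

Step 15
Reactants: 19 diethyl (3-oxobutan-2-yl)phosphonate; 18 the epoxy aldehyde acetate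
Product: 21 β'-hydroxy β-ketophosphonate (C11 to C14 joined to C1; C14 and C11 epimer mixtures), via phosphonate dianion 20 (not isolated)
Conditions: 19, LiN(iPr)2 (2.1 equiv), THF, −78 to 0 °C; then 18, −78 °C; NH4Cl
Reagents that add atoms: none
Why: In this dianion aldol addition the terminal (C13) carbanion of the β-ketophosphonate dianion should add to the aldehyde faster than to the acetate, and the configuration of the new C14 carbinol is inconsequential because this oxygen is eliminated in step 21.

Step 16
Reactants: 21 the ketophosphonate; 10 the aldehyde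
Product: 22 open-chain E-enone (C10=C11) with C6 dithioacetal
Conditions: LiCl, iPr2NEt, MeCN, 0 °C to rt
Reagents that add atoms: none
Why: Horner–Wadsworth–Emmons olefination under mild LiCl/amine conditions should give the E-trisubstituted enone without eliminating the β-hydroxy ketone or epimerizing C9.

Step 17
Reactants: 22 the dithioacetal
Product: 23 seco-aldehyde (C6 aldehyde, C5 iodoalkene)
Conditions: I2, NaHCO3, acetone/H2O, 0 °C
Reagents that add atoms: water, O
Why: Iodine-mediated hydrolysis of the dithioacetal should free the C6 aldehyde under near-neutral conditions that spare the epoxide, the iodoalkene and the enone.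

Step 18
Reactants: 23 the seco-aldehyde
Product: 24 14-membered epoxy enone, (6R)-allylic alcohol with C5=C16 methylene
Conditions: CrCl2 (excess), NiCl2 (cat.), chiral oxazoline–sulfonamide ligand, Et3N, THF/MeCN, rt, high dilution
Reagents that add atoms: none
Why: In this Nozaki–Hiyama–Kishi macrocyclization the alkenylchromium formed through nickel catalysis should add only to the aldehyde and close the 14-membered ring, with the ligand enantiomer chosen to deliver the alkenyl group to the re face of C6 against the Felkin–Anh preference so that the (6R)-alcohol results.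

Step 19
Reactants: 24 the macrocyclic epoxy enone
Product: 27 bicyclic 2,6,8,14-tetrahydroxy 3,9-diacetoxy 12-ketone (rings A and B closed), via C1 radical 25 (not isolated), via titanium enolate 26 (not isolated)
Conditions: Cp2TiCl2 (0.2 equiv), Mn dust, 2,4,6-collidine·HCl, THF, rt, slow addition of 24; aq. NaH2PO4
Reagents that add atoms: none
Why: Cp2TiCl (trivalent titanium, formed from Cp2TiCl2 and Mn and turned over by collidine hydrochloride) should open the C1–C2 epoxide homolytically at the more substituted carbon to give the tertiary C1 radical with the titanium alkoxide on C2, which adds across the ring to C10, the β-carbon of the C10=C11–C12 enone, after which a second trivalent titanium reduces the α-keto radical to a titanium enolate that is protonated at C11. The closest known reaction type is the titanocene-mediated reductive epoxide opening followed by radical conjugate addition, as used for transannular cyclizations of epoxygermacrolides to eudesmanolides. Ring A closes in a 6-endo-trig mode (C1, C14, C13, C12, C11, C10) and the same bond defines ring B (C1 to C10) as a 10-exo-trig closure. C2 keeps the configuration set in step 12; C1 should form its bond anti to the departed oxygen, because the oxygen of the E-derived epoxide lies on the periphery of the macrocycle while C10 approaches from the ring interior; C10 follows from a chair-like transition state of the forming ring A with both macrocycle arms (C2 and C9) pseudo-equatorial, which gives the trans ring fusion; and C11 is set by protonation of the enolate anti to the axial C15 methyl. The step needs C1–O rather than C2–O cleavage (secured by the tertiary versus secondary radical) and conjugate addition faster than attack of the C1 radical on the C5=C16 methylene or its reduction (secured by polarity matching of the nucleophilic radical with the enone and by the low stationary titanium concentration of the catalytic protocol).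

Step 20
Reactants: 27 the bicyclic tetraol
Product: 28 (6S)-allylic chloride (C2, C8 and C14 hydroxyls retained)
Conditions: PPh3, hexachloroacetone, THF, −20 to 0 °C
Reagents that add atoms: hexachloroacetone, ClC(Cl)(Cl)C(=O)C(Cl)(Cl)Cl
Why: In this Appel-type chlorination the oxyphosphonium of the allylic C6 hydroxyl should be displaced by chloride with inversion and without allylic transposition, while the neopentyl C2 and C14 hydroxyls and the tertiary C8 hydroxyl are too hindered to react.

Step 21
Reactants: 28 the chloride
Product: 30 CNP0391614.1 (target), via diacetate 29 (not isolated)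
Conditions: Ac2O, Et3N, DMAP, CH2Cl2, 0 °C to rt; then DBU, 0 °C
Reagents that add atoms: acetic anhydride, CC(=O)OC(C)=O
Why: DMAP-catalysed acetylation of the C2 and C14 hydroxyls should be followed by E1cB loss of the C14 acetoxy group β to the C12 ketone, which gives the C13=C14 enone, while the tertiary C8 hydroxyl stays free.

Compound list
1 | L-arabinose (drawn as the open-chain aldehyde) | O=C[C@H](O)[C@@H](O)[C@@H](O)CO | starting material
2 | 5-O-(tert-butyldiphenylsilyl)-L-arabinofuranose (anomer mixture) | OC1O[C@@H](CO[Si](c2ccccc2)(c2ccccc2)C(C)(C)C)[C@H](O)[C@H]1O | intermediate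
3 | 5-O-TBDPS-1,2-O-isopropylidene-β-L-arabinofuranose | CC1(C)O[C@H]2O[C@@H](CO[Si](c3ccccc3)(c3ccccc3)C(C)(C)C)[C@H](O)[C@H]2O1 | intermediate
4 | 5-O-TBDPS-1,2-O-isopropylidene-β-L-threo-pentofuranos-3-ulose | CC1(C)O[C@H]2O[C@@H](CO[Si](c3ccccc3)(c3ccccc3)C(C)(C)C)C(=O)[C@H]2O1 | intermediate
5 | tert-butyl propionate | CCC(=O)OC(C)(C)C | starting material
6 | 5-O-TBDPS-1,2-O-isopropylidene-3-C-[(1R)-1-(tert-butoxycarbonyl)ethyl]-β-L-lyxofuranose | CC1(C)O[C@H]2O[C@@H](CO[Si](c3ccccc3)(c3ccccc3)C(C)(C)C)[C@](O)([C@@H](C)C(=O)OC(C)(C)C)[C@H]2O1 | intermediate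
7 | γ-lactone on O7 with C6 diethyl dithioacetal, C8 and C9 hydroxyls, C10 O-TBDPS (C6 and C9 chains trans, C18 methyl cis to the C8 hydroxyl) | CCSC(SCC)[C@@H]1OC(=O)[C@H](C)[C@@]1(O)[C@@H](O)CO[Si](c2ccccc2)(c2ccccc2)C(C)(C)C | intermediate
8 | 9-O-acetate of 7 | CCSC(SCC)[C@@H]1OC(=O)[C@H](C)[C@@]1(O)[C@@H](OC(C)=O)CO[Si](c2ccccc2)(c2ccccc2)C(C)(C)C | intermediate
9 | C10 primary alcohol | CCSC(SCC)[C@@H]1OC(=O)[C@H](C)[C@@]1(O)[C@@H](OC(C)=O)CO | intermediate
10 | C10 aldehyde | CCSC(SCC)[C@@H]1OC(=O)[C@H](C)[C@@]1(O)[C@@H](OC(C)=O)C=O | intermediate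
11 | ethyl (E)-2-methyl-4-oxobut-2-enoate | CCOC(=O)/C(C)=C/C=O | starting material
12 | allenyltributylstannane | C=C=C[Sn](CCCC)(CCCC)CCCC | starting material
13 | ethyl (2E,4S)-4-hydroxy-2-methylhept-2-en-6-ynoate | CCOC(=O)/C(C)=C/[C@@H](O)CC#C | intermediate
14 | ethyl (2E,4S)-4-hydroxy-6-iodo-2-methylhepta-2,6-dienoate | CCOC(=O)/C(C)=C/[C@@H](O)CC(I)=C | intermediate
15 | (2E,4S)-6-iodo-2-methylhepta-2,6-diene-1,4-diol | OC/C(C)=C/[C@@H](O)CC(I)=C | intermediate
16 | [(2S,3S)-3-[(1S)-1-hydroxy-3-iodobut-3-enyl]-2-methyloxiran-2-yl]methanol | OC[C@]1(C)O[C@H]1[C@@H](O)CC(I)=C | intermediate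
17 | epoxy aldehyde (C14 aldehyde, C3 hydroxyl, configurations as in 16) | O=C[C@]1(C)O[C@H]1[C@@H](O)CC(I)=C | intermediate
18 | epoxy aldehyde C3 acetate | O=C[C@]1(C)O[C@H]1[C@@H](OC(C)=O)CC(I)=C | intermediate
19 | diethyl (3-oxobutan-2-yl)phosphonate (racemic) | CCOP(=O)(OCC)C(C)C(C)=O | starting material
20 | dilithium dianion of 19 (carbanions at C11 and C13) | [Li+].[Li+].CCOP(=O)(OCC)[C-](C)C(=O)[CH2-] | intermediate
21 | β'-hydroxy β-ketophosphonate with C1–C2 epoxide, C3 acetate and C5 iodoalkene (C11 and C14 epimer mixtures) | CCOP(=O)(OCC)C(C)C(=O)CC(O)[C@]1(C)O[C@H]1[C@@H](OC(C)=O)CC(I)=C | intermediate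
22 | open-chain E-enone with C6 diethyl dithioacetal (C14 epimer mixture) | CCSC(SCC)[C@@H]1OC(=O)[C@H](C)[C@@]1(O)[C@@H](OC(C)=O)/C=C(\C)C(=O)CC(O)[C@]2(C)O[C@H]2[C@@H](OC(C)=O)CC(I)=C | intermediate
23 | seco-aldehyde (C6 aldehyde) | O=C[C@@H]1OC(=O)[C@H](C)[C@@]1(O)[C@@H](OC(C)=O)/C=C(\C)C(=O)CC(O)[C@]2(C)O[C@H]2[C@@H](OC(C)=O)CC(I)=C | intermediate
24 | 14-membered epoxy enone, (6R)-alcohol (C14 epimer mixture) | C=C1C[C@H](OC(C)=O)[C@@H]2O[C@@]2(C)C(O)CC(=O)/C(C)=C/[C@H](OC(C)=O)[C@]3(O)[C@@H](C)C(=O)O[C@H]3[C@@H]1O | intermediate
25 | tertiary C1 radical with titanoxy group on C2 | C=C1C[C@H](OC(C)=O)[C@H](O[Ti](Cl)(C2C=CC=C2)C2C=CC=C2)[C](C)C(O)CC(=O)/C(C)=C/[C@H](OC(C)=O)[C@]3(O)[C@@H](C)C(=O)O[C@H]3[C@@H]1O | intermediate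
26 | bicyclic titanium enolate (C11=C12) | C=C1C[C@H](OC(C)=O)[C@H](O[Ti](Cl)(C2C=CC=C2)C2C=CC=C2)[C@@]2(C)C(O)CC(O[Ti](Cl)(C4C=CC=C4)C4C=CC=C4)=C(C)[C@@H]2[C@H](OC(C)=O)[C@]3(O)[C@@H](C)C(=O)O[C@H]3[C@@H]1O | intermediate
27 | bicyclic 2,6,8,14-tetrahydroxy 3,9-diacetoxy 12-ketone, (6R)-alcohol | C=C1C[C@H](OC(C)=O)[C@H](O)[C@@]2(C)C(O)CC(=O)[C@H](C)[C@@H]2[C@H](OC(C)=O)[C@]3(O)[C@@H](C)C(=O)O[C@H]3[C@@H]1O | intermediate
28 | (6S)-chloride with C2, C8 and C14 hydroxyls | C=C1C[C@H](OC(C)=O)[C@H](O)[C@@]2(C)C(O)CC(=O)[C@H](C)[C@@H]2[C@H](OC(C)=O)[C@]3(O)[C@@H](C)C(=O)O[C@H]3[C@H]1Cl | intermediate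
29 | 2,14-di-O-acetate of 28 | C=C1C[C@H](OC(C)=O)[C@H](OC(C)=O)[C@@]2(C)C(OC(C)=O)CC(=O)[C@H](C)[C@@H]2[C@H](OC(C)=O)[C@]3(O)[C@@H](C)C(=O)O[C@H]3[C@H]1Cl | intermediate
30 | CNP0391614.1 | C=C1C[C@H](OC(C)=O)[C@H](OC(C)=O)[C@@]2(C)C=CC(=O)[C@H](C)[C@@H]2[C@H](OC(C)=O)[C@]2(O)[C@@H](C)C(=O)O[C@H]2[C@H]1Cl | target

Total step count: 21. Longest linear sequence: 14 steps (steps 1 to 8, then 16 to 21).

Steps most likely to fail

Step 19. The C1 radical may be reduced or eliminated before it crosses the ring, it may add to the C5=C16 methylene (6-endo onto C16), or the ring may close on the wrong face of C10. The fallback sets out from 22 and returns at 27; it closes ring A before the macrocycle. The same titanocene conditions on open-chain 22 should give the ring-A cyclohexanone dithioacetal F1 through an acyclic chair transition state with the C2 and C9 chains equatorial; here the only other alkene is the iodoalkene on a freely rotating chain. Hydrolysis with I2/NaHCO3 should give the aldehyde F2, and a CrCl2/NiCl2 coupling with the same chiral ligand then closes ring B between C5 and C6 to give 27.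

Step 18. The ligand may not override the Felkin–Anh preference, so facial selectivity at C6 may be poor or reversed. The fallback sets out from 23 and returns at 24. The CrCl2/NiCl2 cyclization run without ligand should give the (6S)-alcohol macrocycle F3 under substrate control. Mitsunobu esterification with chloroacetic acid (PPh3, DIAD) should invert it to the (6R)-chloroacetate F4, and thiourea/NaHCO3 removes the chloroacetate without touching the acetates to give 24.

Step 5. Lactonization may be trapped on O9 (kinetic closure to the cis lactone) or may equilibrate incompletely. The fallback sets out from 6 and returns at 7; it blocks O9 before the acid is released. TBAF removes the silyl ether of 6 to give the primary alcohol F5. EtSH/TFA followed by 2,2-dimethoxypropane/CSA should tie O9 and O10 into a terminal acetonide, so that the acid can only close on O7, giving the lactone acetonide F6. Aqueous AcOH gives the 9,10-diol F7, and selective silylation of its primary hydroxyl (TBDPSCl, imidazole) returns 7.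

Further compounds
F1 | step 19 | ring-A cyclohexanone with C6 diethyl dithioacetal and C5 iodoalkene (ring B open) | CCSC(SCC)[C@@H]1OC(=O)[C@H](C)[C@@]1(O)[C@@H](OC(C)=O)[C@H]2[C@@H](C)C(=O)CC(O)[C@]2(C)[C@@H](O)[C@@H](OC(C)=O)CC(I)=C
F2 | step 19 | ring-A cyclohexanone C6 aldehyde | O=C[C@@H]1OC(=O)[C@H](C)[C@@]1(O)[C@@H](OC(C)=O)[C@H]2[C@@H](C)C(=O)CC(O)[C@]2(C)[C@@H](O)[C@@H](OC(C)=O)CC(I)=C
F3 | step 18 | 14-membered epoxy enone, (6S)-alcohol | C=C1C[C@H](OC(C)=O)[C@@H]2O[C@@]2(C)C(O)CC(=O)/C(C)=C/[C@H](OC(C)=O)[C@]3(O)[C@@H](C)C(=O)O[C@H]3[C@H]1O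
F4 | step 18 | 14-membered epoxy enone, (6R)-chloroacetate | C=C1C[C@H](OC(C)=O)[C@@H]2O[C@@]2(C)C(O)CC(=O)/C(C)=C/[C@H](OC(C)=O)[C@]3(O)[C@@H](C)C(=O)O[C@H]3[C@@H]1OC(=O)CCl
F5 | step 5 | desilylated aldol adduct (free 5-hydroxyl) | CC1(C)O[C@H]2O[C@@H](CO)[C@](O)([C@@H](C)C(=O)OC(C)(C)C)[C@H]2O1
F6 | step 5 | O7 lactone with C6 dithioacetal and 9,10-O-isopropylidene | CCSC(SCC)[C@@H]1OC(=O)[C@H](C)[C@@]1(O)[C@@H]2COC(C)(C)O2
F7 | step 5 | O7 lactone with C6 dithioacetal and free 9,10-diol | CCSC(SCC)[C@@H]1OC(=O)[C@H](C)[C@@]1(O)[C@@H](O)CO
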